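Target is best reckoned per substrate lost, not per minute.

in all of them: substrate 0.10 M
- south: partner 0.11 M; run made earlier
- north: partner 0.18 M; run made earlier
- north-west: partner 0.22 M; run made earlier
- delta: partner 0.120 M; time 30 min
- zeta: partner 0.240 M; time 30 min

| run | time / min | intermediate / % | target / % | substrate / % | over-reaction product / % | isomer of the product / % |
|---|---|---|---|---|---|---|
| south | 5.00 | 3 | 4 | 90 | 3 | 1 |
| south | 10.0 | 1 | 8 | 85 | 2 | 3 |
| south | 15.0 | 4 | 8 | 81 | 1 | 0 |
| south | 20.0 | 2 | 12 | 79 | 2 | 1 |
| north | 2.50 | 3 | 2 | 96 | 1 | 0 |
| north | 8.00 | 0 | 7 | 85 | 1 | 0 |
| north | 15.0 | 2 | 13 | 73 | 1 | 2 |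
| north | 20.0 | 6 | 18 | 68 | 2 | 2 |
| north-west | 1.50 | 2 | 0 | 94 | 0 | 0 |
| north-west | 4.00 | 3 | 4 | 88 | 0 | 0 |
| north-west | 10.0 | 3 | 11 | 76 | 1 | 2 |
| north-west | 20.0 | 3 | 19 | 62 | 2 | 4 |

(readings scatter by 1.5 percentage points)

- what was read earlier has a scatter of 1.5 percentage points, one standard deviation
- a reading or a percentage of target counts all its forms, free or not
- a reading of substrate is of its free form alone

- which of these there is most of at the end, counted by the substrate in it, delta (substrate / isomer of the product / intermediate / target / over-reaction product)
- which of these there is most of at the end, counted by the substrate in it, zeta (substrate / isomer of the product / intermediate / target / over-reaction product)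
- the largest of these amounts at the end, in percent of the substrate charged, delta
- the largest of these amounts at the end, in percent of the substrate charged, zeta

Two readings seem at odds. The north-west run has twice the partner of the south run, and its substrate time constant, last reading time over ln(charged/left), is 41.8 min against 84.8 min in the south run, so the north-west flask runs twice as fast. Yet target per substrate lost is 0.571 in the south run and 0.500 in the north-west run.

Both fit if partner enters the gain of target and the loss of substrate alike. Divide one rate by the other and time and partner drop out. I reckon substrate as pseudo-first-order, with the time constant inverse to the charge of partner, and I call this yield on substrate lost Y. Taking the north-west value, target equals substrate left at the crossing substrate: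

crossing substrate = Y / (1 + Y) = 33.3%

Scaling the north-west time constant by the charge, I reckon:

delta: time constant 76.7 min, substrate exp(−t/τ) = 67.6%

zeta: time constant 38.4 min, substrate exp(−t/τ) = 45.7%

Both stand above the crossing, so I commit to substrate in delta and in zeta.

The forecast also names substrate for both, with 71% for delta and 50% for zeta, above my figures, holding that “the reaction is first order in partner”.

The flasks give substrate in delta at 68.3% and substrate in zeta at 49.3%, with target, idle adduct counted in, at 16.2% and 24.5%, yields on substrate lost of 0.511 and 0.483.

    partner + target → over-reaction product (k = 0.00170 M⁻¹ s⁻¹)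
    substrate + target ⇌ idle adduct, settled at all times (K = 14.0 M⁻¹)
    intermediate ⇌ isomer of the product (K = 2.20, k = 7.40 × 10⁻⁴ s⁻¹)
    crystals ⇌ released group, rate k4*(cs4 - [released group]) while solid is left; crystals form when [released group] > cs4 (solubility = 18.0 mM, k = 0.00200 s⁻¹)
    substrate + partner → intermediate + released group (k = 0.00150 M⁻¹ s⁻¹)
    intermediate ⇌ target (K = 2.40, k = 0.0250 s⁻¹)

Give the zeta flask 0.96 M of partner and hold the time: the same scaling gives a time constant of 9.59 min and substrate 4.38%, below the crossing. That flask holds 11.6% of substrate, higher than reckoned but still below the crossing. Its yield on substrate lost is 0.243, less than the north-west reading, and with target at 21.5% the species ahead is over-reaction product, at 46.7%.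

All runs were computed for substances that don't exist; scatter was added.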